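Equal, independent sites cannot put 2.2% of bis adduct into the violet run at 0.500 h: they allow 0.354%, and a reading scatters by 0.3 percentage points. So says Ada, who made the forecast; Ben holds to equal sites all the same.

| flask | substrate | partner | remark | time |
|---|---|---|---|---|
| violet | 4.7 mM | 1.5 equiv | run made earlier |  |
| red | 14 mM | 1.5 equiv | run made earlier |  |
| grey | 29 mM | 1.5 equiv | run made earlier |  |
| amber | 20 mM | 1.7 equiv | run made earlier |  |
| theta | 5.0 mM | 0.750 equiv |  | 5.0 h |
| beta | 5.0 mM | 4.50 equiv |  | 5.0 h |
| eta | 20 mM | 1.50 equiv |  | 5.0 h |
| zeta | 40 mM | 6.00 equiv |  | 5.0 h |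
| gamma | 40 mM | 1.00 equiv |  | 5.0 h |

| run | time / h | single product / % | bis adduct / % |
|---|---|---|---|
| violet | 0.200 | 4.2 | 0 |
| violet | 0.500 | 8.1 | 2.2 |
| violet | 1.00 | 11.9 | 5.5 |
| violet | 2.50 | 14.2 | 13.3 |
| red | 0.200 | 9.5 | 2.3 |
| red | 0.500 | 14.3 | 9.0 |
| red | 1.00 | 15.8 | 15.0 |
| red | 2.50 | 12.2 | 18.9 |
| grey | 0.333 | 14.8 | 11.6 |
| grey | 0.833 | 13.6 | 18.1 |
| grey | 1.50 | 12.0 | 18.7 |
| grey | 2.50 | 11.2 | 18.8 |
| amber | 0.333 | 14.4 | 9.9 |
| amber | 0.833 | 13.5 | 17.5 |
| amber | 1.50 | 11.6 | 19.1 |
| amber | 2.50 | 10.1 | 18.3 |

(scatter of a reading: 0.3 percentage points)

- the earlier runs were read with a standard deviation of 0.3 percentage points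
- the share counts what is present at the end, not what went on to other products

1. ranking by share of single product in all that became single product or bis adduct or triple product, from high to low, at 5.0 h (theta / beta / eta / zeta / gamma)
2. the share of single product in all that became single product or bis adduct or triple product of the flask you put first, at 5.0 h
3. the share of single product in all that became single product or bis adduct or triple product of the flask you put last, at 5.0 h

Their scale is the ratio of the rate constant of partner on single product to that on substrate, s. Ben's view is its zero: single product keeps 2 of the 3 sites of substrate, so s = 0.667. Ada reads it early in a run, where bis adduct stands at s/2 times the square of the converted fraction, taken as single product plus bis adduct. My reading of violet at 0.500 h, which carries the scatter of its small bis adduct figure, gives 4.15 for this selectivity factor; the forecast says near 4.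

Ben answers that this rests on one small reading, and the earliest violet reading is his region. At 0.200 h violet read 0% of bis adduct; his s predicts 0.0588% and Ada's 0.366%, a gap of 0.31 points against a scatter of 0.3 points.

Both accept the forecast's “each step second order in partner”. Partner then cancels between the steps, and the share of single product follows from r, the fraction of substrate left: (r^s − r) divided by (1 − s)(1 − r). The forecast puts the time integral of the first rate constant times [partner] at 0.35 for theta, so r there is about 70.0%. There Ben gets 88.4%, and I get 50.0% with the s read from violet.

The forecast: theta > gamma > eta > beta > zeta, with 50% first and 0% last.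

The flask gives theta > gamma > eta > beta > zeta, with theta at 49.1% and zeta at 0%, so Ada's figure stands and Ben's 88.4% does not.

    substrate + partner → single product (k = 0.550 /M/min)
    partner → decomposed reagent (k = 5.70 × 10⁻⁴ /min)
    partner + single product → bis adduct (k = 2.40 /M/min)
    single product → over-reaction product (k = 2.80 × 10⁻⁶ /min)
    partner + bis adduct → triple product (k = 1.50 /M/min)

At 5.00 h theta keeps 71% of its substrate, and s on that r gives 50.7%. Theta read at 2.0 h keeps 82% of its substrate; s gives a share of 67.2%, and the flask's share is 66.0%.

The earlier runs and the new flask are simulated for substances that don't exist; the scatter is artificial.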